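**Plan**
- Retrosynthesis: the O–alkyl bonds at C5 (methyl) and C3′ (isopropyl) are restored first, then ring C is opened at C4–C4a and at O1–C2.
- The three-carbon bridge is then cut at C3–C4 (chloroformate carbon) and at C2≡C3 (ring B aldehyde carbon plus one carbon from CBr4); the O1 oxygen goes back to a C–H bond of tetramethoxybenzene.
- Enabling feature: C4a is the only unsubstituted carbon of ring A, ortho to C8a–O1 and to the C5 methoxy carbon and para to the C7 methoxy carbon, so the C4 acyl carbon can enter only there.
- Forward: the ring A phenol (one step) and the ring B arylpropiolate (three steps) are joined through O1–C2 by conjugate addition; saponification, closure of ring C by acylation at C4a, then BCl3 frees the C5 and C3′ hydroxyls.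
- Stereochemistry: the target has no stereocentre; the only stereo-element is the Z alkene of the open-chain acid, set by anti addition to the alkyne and absorbed into the aromatic pyranone.

Key step: step 7

Remark on the chemistry: 1,2,3,4-tetramethoxybenzene and 3-hydroxy-4,5-dimethoxybenzaldehyde are taken as catalogue compounds, and the conjugate adduct is carried forward as the Z isomer expected from anti addition.

**Step 1**
Reactants: 1 1,2,3,4-tetramethoxybenzene
Product: 4 2,3,4,5-tetramethoxyphenol, via aryllithium 2 (not isolated), via dimethyl arylboronate 3 (not isolated)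
Conditions: n-BuLi, TMEDA, THF, 0 °C; B(OMe)3, −78 °C to rt; AcOH, 30% aq. H2O2, 0 °C to rt
Reagents that add atoms: hydrogen peroxide, OO
Why: Directed ortho-lithiation next to a methoxy group (the two free positions of 1 are equivalent by symmetry), borylation and peroxide oxidation of the arylboronate with aryl migration from boron to oxygen form a standard one-flask arene-to-phenol conversion that leaves aryl methyl ethers untouched.

**Step 2**
Reactants: 5 3-hydroxy-4,5-dimethoxybenzaldehyde
Product: 6 3-isopropoxy-4,5-dimethoxybenzaldehyde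
Conditions: 2-bromopropane, K2CO3, DMF, 60 °C
Reagents that add atoms: 2-bromopropane, CC(C)Br
Why: Williamson ether synthesis on the potassium phenoxide; the isopropyl ether is chosen because it withstands n-BuLi, carbonate, hydroxide and trifluoroacetic anhydride yet falls to BCl3 in the last step.

**Step 3**
Reactants: 6 3-isopropoxy-4,5-dimethoxybenzaldehyde
Product: 7 5-(2,2-dibromovinyl)-1-isopropoxy-2,3-dimethoxybenzene
Conditions: CBr4, PPh3, CH2Cl2, 0 °C
Reagents that add atoms: carbon tetrabromide, BrC(Br)(Br)Br
Why: First stage of the Corey–Fuchs homologation, in which the ylide Ph3P=CBr2 formed from PPh3 and CBr4 olefinates the aldehyde in a Wittig reaction, an electron-rich benzaldehyde being a routine substrate.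

**Step 4**
Reactants: 7 5-(2,2-dibromovinyl)-1-isopropoxy-2,3-dimethoxybenzene; 8 ethyl chloroformate
Product: 10 ethyl 3-(3-isopropoxy-4,5-dimethoxyphenyl)prop-2-ynoate, via lithium arylacetylide 9 (not isolated)
Conditions: n-BuLi (2.1 equiv), THF, −78 °C; then ClCO2Et, −78 °C to rt
Reagents that add atoms: none
Why: Second stage of the Corey–Fuchs homologation, in which bromine–lithium exchange and Fritsch–Buttenberg–Wiechell rearrangement give the lithium acetylide, whose C-acylation by the chloroformate at low temperature is the usual entry to arylpropiolates.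

**Step 5**
Reactants: 4 2,3,4,5-tetramethoxyphenol; 10 ethyl 3-(3-isopropoxy-4,5-dimethoxyphenyl)prop-2-ynoate
Product: 11 ethyl (Z)-3-(3-isopropoxy-4,5-dimethoxyphenyl)-3-(2,3,4,5-tetramethoxyphenoxy)prop-2-enoate
Conditions: Cs2CO3 (0.3 equiv), DMF, 50 °C
Reagents that add atoms: none
Why: Base-catalysed oxa-Michael addition of the phenoxide to the β-carbon of the ynoate forms O1–C2, and protonation anti to the incoming oxygen should favour the Z ester with the ester cis to the aryloxy group, a minor E isomer being removed by chromatography.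

**Step 6**
Reactants: 11 ethyl (Z)-3-(3-isopropoxy-4,5-dimethoxyphenyl)-3-(2,3,4,5-tetramethoxyphenoxy)prop-2-enoate
Product: 12 (Z)-3-(3-isopropoxy-4,5-dimethoxyphenyl)-3-(2,3,4,5-tetramethoxyphenoxy)prop-2-enoic acid
Conditions: LiOH·H2O, THF/MeOH/H2O, 40 °C; then 1 M HCl to pH 3
Reagents that add atoms: lithium hydroxide, [Li+].[OH-]
Why: Saponification of the ethyl ester under mild conditions, where hydroxide should attack the ester carbonyl faster than the donor-deactivated β-carbon, so the aryl vinyl ether and the Z geometry are kept.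

**Step 7**
Reactants: 12 (Z)-3-(3-isopropoxy-4,5-dimethoxyphenyl)-3-(2,3,4,5-tetramethoxyphenoxy)prop-2-enoic acid
Product: 14 2-(3-isopropoxy-4,5-dimethoxyphenyl)-5,6,7,8-tetramethoxy-4H-chromen-4-one (3′-O-isopropyl-5-O-methyl Gardenin C), via mixed trifluoroacetic anhydride 13 (not isolated)
Conditions: (CF3CO)2O, CH2Cl2, 0 °C to rt
Reagents that add atoms: none
Why: Trifluoroacetic anhydride turns the acid into the mixed anhydride 13, whose acylium-like carbonyl carbon is attacked by C4a of ring A, and loss of the proton from the σ-complex gives the 4-pyranone; this is an intramolecular Friedel–Crafts acylation, the ring-closing step of the classical flavone synthesis from β-aryloxycinnamic acids. Ring C closes in the 6-exo-trig mode at the anhydride carbonyl (6-exo-dig if a free acylium ion is involved), with C4–C4a as the only new skeletal bond. No stereocentre is formed. Within ring A no site control is needed, because C4a is its only unsubstituted carbon and is activated by O1 and the C5 methoxy group (ortho) and by the C7 methoxy group (para). Closure onto ring B to a five-membered indenone is excluded by the Z geometry, which holds the carboxyl group cis to the aryloxy oxygen and out of reach of ring B. The absence of a Lewis acid should keep the isopropyl and methyl ethers intact.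

**Step 8**
Reactants: 14 2-(3-isopropoxy-4,5-dimethoxyphenyl)-5,6,7,8-tetramethoxy-4H-chromen-4-one
Product: 16 Gardenin C (5-hydroxy-2-(3-hydroxy-4,5-dimethoxyphenyl)-6,7,8-trimethoxy-4H-chromen-4-one), via bis(dichloroboryl) ether 15 (not isolated)
Conditions: BCl3 (1 M in CH2Cl2, 4 equiv), CH2Cl2, −78 to 0 °C; then H2O
Reagents that add atoms: none
Why: BCl3 cleaves the secondary alkyl aryl ether (standard isopropyl ether deprotection, methyl ethers reacting much more slowly) and, through a six-membered chelate between the C4 carbonyl and the C5 oxygen, demethylates only the peri methoxy group (chelation-controlled 5-O-demethylation of polymethoxyflavones), and aqueous work-up hydrolyses the boron aryloxides.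

**Compound list**
1 | 1,2,3,4-tetramethoxybenzene | COc1ccc(OC)c(OC)c1OC | starting material
2 | (2,3,4,5-tetramethoxyphenyl)lithium | [Li]c1cc(OC)c(OC)c(OC)c1OC | intermediate
3 | dimethyl (2,3,4,5-tetramethoxyphenyl)boronate | COB(OC)c1cc(OC)c(OC)c(OC)c1OC | intermediate
4 | 2,3,4,5-tetramethoxyphenol | Oc1cc(OC)c(OC)c(OC)c1OC | intermediate
5 | 3-hydroxy-4,5-dimethoxybenzaldehyde | COc1cc(C=O)cc(O)c1OC | starting material
6 | 3-isopropoxy-4,5-dimethoxybenzaldehyde | COc1cc(C=O)cc(OC(C)C)c1OC | intermediate
7 | 5-(2,2-dibromovinyl)-1-isopropoxy-2,3-dimethoxybenzene | COc1cc(C=C(Br)Br)cc(OC(C)C)c1OC | intermediate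
8 | ethyl chloroformate | CCOC(=O)Cl | starting material
9 | lithium (3-isopropoxy-4,5-dimethoxyphenyl)acetylide | [Li]C#Cc1cc(OC)c(OC)c(OC(C)C)c1 | intermediate
10 | ethyl 3-(3-isopropoxy-4,5-dimethoxyphenyl)prop-2-ynoate | CCOC(=O)C#Cc1cc(OC)c(OC)c(OC(C)C)c1 | intermediate
11 | ethyl (Z)-3-(3-isopropoxy-4,5-dimethoxyphenyl)-3-(2,3,4,5-tetramethoxyphenoxy)prop-2-enoate | CCOC(=O)/C=C(\Oc1cc(OC)c(OC)c(OC)c1OC)c1cc(OC)c(OC)c(OC(C)C)c1 | intermediate
12 | (Z)-3-(3-isopropoxy-4,5-dimethoxyphenyl)-3-(2,3,4,5-tetramethoxyphenoxy)prop-2-enoic acid | OC(=O)/C=C(\Oc1cc(OC)c(OC)c(OC)c1OC)c1cc(OC)c(OC)c(OC(C)C)c1 | intermediate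
13 | (Z)-3-(3-isopropoxy-4,5-dimethoxyphenyl)-3-(2,3,4,5-tetramethoxyphenoxy)prop-2-enoic trifluoroacetic anhydride | FC(F)(F)C(=O)OC(=O)/C=C(\Oc1cc(OC)c(OC)c(OC)c1OC)c1cc(OC)c(OC)c(OC(C)C)c1 | intermediate
14 | 2-(3-isopropoxy-4,5-dimethoxyphenyl)-5,6,7,8-tetramethoxy-4H-chromen-4-one | COc1cc(-c2cc(=O)c3c(OC)c(OC)c(OC)c(OC)c3o2)cc(OC(C)C)c1OC | intermediate
15 | 5-(dichloroboryloxy)-2-[3-(dichloroboryloxy)-4,5-dimethoxyphenyl]-6,7,8-trimethoxy-4H-chromen-4-one | COc1cc(-c2cc(=O)c3c(OB(Cl)Cl)c(OC)c(OC)c(OC)c3o2)cc(OB(Cl)Cl)c1OC | intermediate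
16 | Gardenin C | COc1cc(-c2cc(=O)c3c(O)c(OC)c(OC)c(OC)c3o2)cc(O)c1OC | target

**Step count**
Total: 8 steps. Longest linear sequence: 7 steps (steps 2 to 8, from 5).

**Steps most likely to fail**

Step 7. The mixed anhydride of a donor-stabilised acrylic acid may ionise too slowly for acylation to proceed, or acid-induced Z to E isomerisation may open the way to closure onto ring B. Fallback: setting out from phenol 4, Fries-type C-acetylation at the same free carbon (AcOH, BF3·OEt2, 80 °C) should give 1-(2-hydroxy-3,4,5,6-tetramethoxyphenyl)ethan-1-one F1. Claisen–Schmidt condensation with aldehyde 6 (KOH, EtOH, rt) should give (E)-1-(2-hydroxy-3,4,5,6-tetramethoxyphenyl)-3-(3-isopropoxy-4,5-dimethoxyphenyl)prop-2-en-1-one F2. Oxidative cyclisation of this hydroxychalcone (catalytic I2, DMSO, 120 °C) returns to the route at flavone 14.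

Step 5. Addition of a hindered, ortho-substituted phenoxide to an electron-rich arylalkynoate may be sluggish, and control of the alkene geometry may be poor. Fallback: setting out from ynoate 10, anti hydroiodination (NaI, AcOH, 70 °C) should give ethyl (Z)-3-iodo-3-(3-isopropoxy-4,5-dimethoxyphenyl)prop-2-enoate F3. Ullmann-type C–O coupling with phenol 4 (CuI, N,N-dimethylglycine, Cs2CO3, dioxane, 90 °C), which keeps the configuration at the vinyl carbon, returns to the route at ester 11.

Step 8. Dealkylation may run on to the methoxy groups next to the new boron aryloxides (C6, C4′), or loss of the isopropyl group may stay incomplete. Fallback: the two ethers are removed in separate operations of different mechanism. Setting out from 14, protonolysis of the secondary ether (conc. H2SO4 in AcOH, rt) should give 3′-hydroxy-5,6,7,8,4′,5′-hexamethoxyflavone F4. Chelation-controlled demethylation at C5 alone (AlCl3, MeCN, rt; then dilute HCl) then arrives at target 16.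

**Further compounds**
F1 | step 7 | 1-(2-hydroxy-3,4,5,6-tetramethoxyphenyl)ethan-1-one | CC(=O)c1c(O)c(OC)c(OC)c(OC)c1OC
F2 | step 7 | (E)-1-(2-hydroxy-3,4,5,6-tetramethoxyphenyl)-3-(3-isopropoxy-4,5-dimethoxyphenyl)prop-2-en-1-one | COc1cc(/C=C/C(=O)c2c(O)c(OC)c(OC)c(OC)c2OC)cc(OC(C)C)c1OC
F3 | step 5 | ethyl (Z)-3-iodo-3-(3-isopropoxy-4,5-dimethoxyphenyl)prop-2-enoate | CCOC(=O)/C=C(\I)c1cc(OC)c(OC)c(OC(C)C)c1
F4 | step 8 | 3′-hydroxy-5,6,7,8,4′,5′-hexamethoxyflavone | COc1cc(-c2cc(=O)c3c(OC)c(OC)c(OC)c(OC)c3o2)cc(O)c1OC
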